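## Analysis of the target

Compound 28 is built from two flavanone units (2-arylchroman-4-ones). They are joined by a diaryl ether between C4' of ring B of unit 1 and C6'' of ring A of unit 2. Unit 1 carries 5-OH and 7-OMe. Unit 2 carries 5''-OH, 7''-OMe and 4'''-OH, so its ring A is pentasubstituted and the ether oxygen at C6'' sits between two oxygen-bearing carbons.

The only stereocentres are C2 and C2'', both S. They lie far apart across the diaryl ether and cannot influence each other, so each has to be set by a reagent.

Flavanones lose configuration at C2 by retro-oxa-Michael opening to 2'-hydroxychalcones, most readily under base and when the 5-hydroxyl is free. The phloroglucinol-type rings are sensitive to electrophiles and oxidants. At the end three phenols must be free while two methyl ethers stay in place.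

The difficulty is the combination of a crowded central ring, twofold absolute stereocontrol and selective unveiling of the peri phenols. The strategy rests on one feature: C3 and C4 (and C3'' and C4'') carry nothing except the ketone. Each pyranone ring can therefore be closed as a C3=C4 alkene between a vinyl group on C4a and an allyl ether at C2, and the oxygen at C4 can be added afterwards.

## Retrosynthetic reasoning

**28 from 27.** The last operation is deprotection only. The peri methyl ethers at O5 and O5'' and the benzyl ether at O4''' are removed in one chelation-controlled Lewis-acid dealkylation. The C4 and C4'' carbonyl groups direct the reagent to their neighbours, so the 7- and 7''-methyl ethers need no differentiation earlier. This is why the phenols are carried as methyl and benzyl ethers.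

**27 from 24 by way of 26.** The two ketones are traced back to the styrene-type double bonds C3=C4 and C3''=C4''. C4 is benzylic to a very electron-rich ring, so a radical hydration places the oxygen there and not at C3. A mild oxidation then gives the ketone. Neither operation touches C2 or C2''.

**24 from 23 (key disconnection).** Both C3=C4 bonds are cut by retro-metathesis, which returns a vinyl group on each C4a and an allyl ether at each C2. Cutting here moves both stereocentres out of the rings into acyclic 1-arylallyl aryl ethers, a motif for which a catalytic asymmetric C–O bond formation exists. Both rings are then formed by one reaction applied twice. The forward reaction has to close two six-membered rings from four alkenes without intermolecular metathesis and without moving the allylic double bonds.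

**23 from 22 and 20.** The O1–C2 bond is cut. The forward reaction is a branched-selective asymmetric allylic etherification between the phenol 22 and the linear carbonate 20, and it sets C2.

**20 from 14 by way of 19, 17 and 16.** The cinnamyl carbonate is unfolded to a nitrile by functional-group changes. The nitrile is chosen because it activates the ring B precursor for the ether-forming substitution at the start. It also stays inert while the phenol end of the central fragment is used first.

**14 from 13 and 5.** The O1''–C2'' bond is cut in the same way and C2'' is set by the same catalyst. The central fragment acts first as nucleophile (13) and only later as electrophile (20), so no protecting group is needed to keep it from reacting with itself.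

**13 from 6 and 7 by way of 12, 10 and 8.** The diaryl ether is cut first, at the stage where the symmetric phenol 6 and the activated fluoride 7 are the simplest possible partners. The formyl group of 6 is then exchanged for a hydroxyl group (10) and a new formyl group is placed ortho to that hydroxyl group (12). This turns the symmetric substitution pattern of 6 into that of ring A of unit 2. Methylenation gives 13.

**5 from 1 by way of 4 and 2; 22 from 21.** The remaining pieces are a two-carbon homologation of 1 to the linear carbonate 5 and a methylenation of 21.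

## Alternatives that were turned down

**Alternative 1:** Ring C of unit 1 is cut at C4a–C4, C4–C3 and O1–C2.
- Forward key step: a palladium-catalysed three-component carbonylative coupling of the iodophenol A2 with the aryl alkyne A3, the C4 carbon coming from the gas phase. The resulting ynone closes under amine base to the bis-flavone A1.
- For it: the step is convergent, forms three bonds at once and delivers C4 directly at the ketone oxidation level. No hydration or oxidation is needed, and no configurationally labile ether has to be carried. On these points it is stronger than the chosen route.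
- Against it: A1 has sp2 centres at C2 and C2''. Both stereocentres of 28 would have to be made afterwards by a twofold enantioselective conjugate reduction of two different, electron-rich chromones. These are poor acceptors, over-reduction is easy, and incomplete control gives diastereomers. A3 must already contain the finished unit 2, so the route is linear in that unit. Oxidative addition into the doubly ortho-substituted, electron-rich A2 is slow, and 5-exo closure to an aurone competes with the 6-endo mode.
- In its place the chosen strategy sets C2 and C2'' at the moment their C–O bonds are made, never passes through a planar C2, and builds both units with the same two reactions.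

**Alternative 2:** C2–C3 and C2''–C3'' are cut.
- Forward key step: a strong alkoxide base converts the bis(O-aroyl) acetophenone A5 into the bis(1,3-diketone) A4 by twofold O-to-C acyl transfer. Acid cyclodehydration would then give A1.
- For it: the chemistry is classical, metal-free and cheap, and the regiochemistry is unambiguous. In robustness of the bond-forming steps it is at least equal to the chosen route.
- Against it: it ends at the same bis-flavone A1 and therefore has the same unsolved problem of two late stereocentres. It also needs two C-acetylated, crowded phenols, one of them on the pentasubstituted ring, and exposes the material to strong base and then strong acid.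
- The chosen strategy needs more steps to assemble 23, but its stereochemistry is fixed by a catalyst early and then only preserved.

**Alternative 3:** Ring A of unit 1 is cut at C4a–C5 and C8–C8a.
- Forward key step: the electron-rich diene A7 adds across C5=C6 of the sulfinyl dihydropyranone A8, taken here as the phenyl sulfoxide. Elimination of the sulfinyl group and of one methoxy group aromatises ring A to give A6.
- For it: the polarity of A7 fixes the 5-oxygen and 7-methoxy pattern. The 5-hydroxyl arrives free, so unit 1 needs no peri-demethylation, and the ketone is present from the start. On these points it is stronger than the chosen route.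
- Against it: only ring A of unit 1 can be made this way. The ring A of unit 2, with its aryloxy group at C6'', must be built earlier by other means, so A8 already carries the complete unit 2 and the sequence is long and linear. In A8 the C2 stereocentre is β to the enone carbonyl with O1 as a leaving group, so the thermal cycloaddition invites ring opening. The silyl ketene acetal A7 can also attack the C4'' ketone or act as a Michael donor. A 5''-demethylation is still required at the end.
- The chosen strategy treats the two units alike, keeps the risk in one twofold ring closure, and draws its substrate from simple arenes.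

Key step: step 15

## Route

Assumption: L is (Sa,Sc,Sc)-O,O'-(1,1'-binaphthalene-2,2'-diyl) N,N-bis(1-phenylethyl)phosphoramidite. This enantiomer is taken to deliver the (S)-configured branched aryl ethers from (E)-3-arylallyl carbonates. The sense would be confirmed on a model ether, and the mirror-image ligand would be used in steps 8 and 14 if it proved opposite.

Step 1
Reactants: 1 4-(benzyloxy)benzaldehyde
Product: 2 ethyl (E)-3-[4-(benzyloxy)phenyl]prop-2-enoate
Conditions: (EtO)2P(O)CH2CO2Et, NaH, THF, 0 °C to rt
Reagents that add atoms: triethyl phosphonoacetate, CCOC(=O)CP(=O)(OCC)OCC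
Why: Horner–Wadsworth–Emmons olefination of an aromatic aldehyde with a stabilised phosphonate anion, which should give the (E)-cinnamate.

Step 2
Reactants: 2 ethyl (E)-3-[4-(benzyloxy)phenyl]prop-2-enoate
Product: 4 (E)-3-[4-(benzyloxy)phenyl]prop-2-en-1-ol, via enal 3 (not isolated)
Conditions: i-Bu2AlH (2.5 equiv), CH2Cl2, −78 to 0 °C; aq. potassium sodium tartrate
Reagents that add atoms: none
Why: 1,2-Reduction of a conjugated ester by i-Bu2AlH; the aldehyde released on collapse of the hemiacetal is reduced faster than the ester, and the double bond is not touched.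

Step 3
Reactants: 4 (E)-3-[4-(benzyloxy)phenyl]prop-2-en-1-ol
Product: 5 (E)-3-[4-(benzyloxy)phenyl]prop-2-en-1-yl methyl carbonate
Conditions: ClCO2Me, pyridine, CH2Cl2, 0 °C
Reagents that add atoms: methyl chloroformate, COC(=O)Cl
Why: Acylation of a primary allylic alcohol; the methyl carbonate is the standard leaving group for iridium allyl chemistry because it ionises easily and releases its own base.

Step 4
Reactants: 6 syringaldehyde; 7 4-fluorobenzonitrile
Product: 8 4-(4-formyl-2,6-dimethoxyphenoxy)benzonitrile
Conditions: K2CO3, DMSO, 120 °C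
Reagents that add atoms: none
Why: Nucleophilic aromatic substitution; the para-cyano group stabilises the Meisenheimer intermediate and fluoride is the best leaving group, which should compensate for the hindered, formyl-deactivated phenoxide.

Step 5
Reactants: 8 4-(4-formyl-2,6-dimethoxyphenoxy)benzonitrile
Product: 10 4-(4-hydroxy-2,6-dimethoxyphenoxy)benzonitrile, via aryl formate 9 (not isolated)
Conditions: mCPBA, CH2Cl2, 0 °C to rt; then Et3N (cat.), MeOH, rt
Reagents that add atoms: 3-chloroperoxybenzoic acid, OOC(=O)c1cccc(Cl)c1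
Why: Baeyer–Villiger oxidation of an aryl aldehyde (Dakin-type); the trioxygenated ring with its para oxygen donor migrates in preference to hydrogen, the formate is cleaved by methanolysis, and the nitrile is inert to the peracid.

Step 6
Reactants: 10 4-(4-hydroxy-2,6-dimethoxyphenoxy)benzonitrile
Product: 12 4-(3-formyl-4-hydroxy-2,6-dimethoxyphenoxy)benzonitrile, via salicyl alcohol 11 (not isolated)
Conditions: MgCl2, Et3N, (CH2O)n, MeCN, 80 °C
Reagents that add atoms: formaldehyde (from paraformaldehyde), C=O
Why: Magnesium-mediated ortho-formylation of a phenol; the magnesium phenoxide delivers formaldehyde only to the position next to oxygen (the two ortho positions are equivalent), and a second formaldehyde accepts hydride from the hydroxymethyl intermediate.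

Step 7
Reactants: 12 4-(3-formyl-4-hydroxy-2,6-dimethoxyphenoxy)benzonitrile
Product: 13 4-(3-ethenyl-4-hydroxy-2,6-dimethoxyphenoxy)benzonitrile
Conditions: Ph3PCH3Br, KOtBu (2.5 equiv each), THF, 0 °C to rt
Reagents that add atoms: methyltriphenylphosphonium bromide, [Br-].C[P+](c1ccccc1)(c1ccccc1)c1ccccc1
Why: Wittig methylenation of a salicylaldehyde with excess ylide (one equivalent is consumed by the phenol); the non-enolisable aryl nitrile reacts far more slowly than the aldehyde.

Step 8
Reactants: 13 4-(3-ethenyl-4-hydroxy-2,6-dimethoxyphenoxy)benzonitrile; 5 (E)-3-[4-(benzyloxy)phenyl]prop-2-en-1-yl methyl carbonate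
Product: 14 4-{4-[(1S)-1-(4-benzyloxyphenyl)prop-2-enoxy]-3-ethenyl-2,6-dimethoxyphenoxy}benzonitrile
Conditions: 13, NaH, THF, 0 °C; then 5, [Ir(cod)Cl]2 (2 mol%), L (4 mol%), catalyst pre-activated with n-PrNH2, THF, rt
Reagents that add atoms: none
Why: Iridium-catalysed asymmetric allylic etherification; the cyclometalated monovalent iridium phosphoramidite complex ionises the carbonate, and the aryloxide attacks the aryl-bearing terminus of the allyl ligand on the face away from the metal, so the branched ether forms and the ligand sets C2'' as S.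

Step 9
Reactants: 14 4-{4-[(1S)-1-(4-benzyloxyphenyl)prop-2-enoxy]-3-ethenyl-2,6-dimethoxyphenoxy}benzonitrile
Product: 16 4-{4-[(1S)-1-(4-benzyloxyphenyl)prop-2-enoxy]-3-ethenyl-2,6-dimethoxyphenoxy}benzaldehyde, via aldimine 15 (not isolated)
Conditions: i-Bu2AlH (1.3 equiv), toluene, −78 °C; then aq. potassium sodium tartrate, pH 5
Reagents that add atoms: water, O
Why: Partial reduction of an aryl nitrile to the N-aluminated imine, which is hydrolysed on work-up; terminal alkenes and the ethers are inert at −78 °C, and the weakly acidic work-up spares the ionisable allylic ether.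

Step 10
Reactants: 16 4-{4-[(1S)-1-(4-benzyloxyphenyl)prop-2-enoxy]-3-ethenyl-2,6-dimethoxyphenoxy}benzaldehyde
Product: 17 ethyl (E)-3-(4-{4-[(1S)-1-(4-benzyloxyphenyl)prop-2-enoxy]-3-ethenyl-2,6-dimethoxyphenoxy}phenyl)prop-2-enoate
Conditions: (EtO)2P(O)CH2CO2Et, NaH, THF, 0 °C to rt
Reagents that add atoms: triethyl phosphonoacetate, CCOC(=O)CP(=O)(OCC)OCC
Why: Horner–Wadsworth–Emmons olefination as in step 1; the phosphonate anion is too weak a base to deprotonate the C2''–H.

Step 11
Reactants: 17 ethyl (E)-3-(4-{4-[(1S)-1-(4-benzyloxyphenyl)prop-2-enoxy]-3-ethenyl-2,6-dimethoxyphenoxy}phenyl)prop-2-enoate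
Product: 19 (E)-3-(4-{4-[(1S)-1-(4-benzyloxyphenyl)prop-2-enoxy]-3-ethenyl-2,6-dimethoxyphenoxy}phenyl)prop-2-en-1-ol, via enal 18 (not isolated)
Conditions: i-Bu2AlH (2.5 equiv), CH2Cl2, −78 to −20 °C; aq. potassium sodium tartrate
Reagents that add atoms: none
Why: 1,2-Reduction of the conjugated ester as in step 2; the aryl allyl ether and the alkenes do not react with the hydride at low temperature.

Step 12
Reactants: 19 (E)-3-(4-{4-[(1S)-1-(4-benzyloxyphenyl)prop-2-enoxy]-3-ethenyl-2,6-dimethoxyphenoxy}phenyl)prop-2-en-1-ol
Product: 20 (E)-3-(4-{4-[(1S)-1-(4-benzyloxyphenyl)prop-2-enoxy]-3-ethenyl-2,6-dimethoxyphenoxy}phenyl)prop-2-en-1-yl methyl carbonate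
Conditions: ClCO2Me, pyridine, CH2Cl2, 0 °C
Reagents that add atoms: methyl chloroformate, COC(=O)Cl
Why: Acylation of the primary allylic alcohol as in step 3, under buffered non-acidic conditions that leave the ether at C2'' intact.

Step 13
Reactants: 21 2-hydroxy-4,6-dimethoxybenzaldehyde
Product: 22 2-ethenyl-3,5-dimethoxyphenol
Conditions: Ph3PCH3Br, KOtBu (2.5 equiv each), THF, 0 °C to rt; neutral work-up, used at once
Reagents that add atoms: methyltriphenylphosphonium bromide, [Br-].C[P+](c1ccccc1)(c1ccccc1)c1ccccc1
Why: Wittig methylenation of a salicylaldehyde with excess ylide; the product is an electron-rich vinylphenol, so it is kept away from acid and is made immediately before step 14.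

Step 14
Reactants: 22 2-ethenyl-3,5-dimethoxyphenol; 20 (E)-3-(4-{4-[(1S)-1-(4-benzyloxyphenyl)prop-2-enoxy]-3-ethenyl-2,6-dimethoxyphenoxy}phenyl)prop-2-en-1-yl methyl carbonate
Product: 23 1-{[(1S)-1-(4-{4-[(1S)-1-(4-benzyloxyphenyl)prop-2-enoxy]-3-ethenyl-2,6-dimethoxyphenoxy}phenyl)prop-2-en-1-yl]oxy}-2-ethenyl-3,5-dimethoxybenzene, the (S,S)-bis(1-arylallyl 2-vinylaryl ether)
Conditions: 22, NaH, THF, 0 °C; then 20, [Ir(cod)Cl]2 (2 mol%), L (4 mol%), catalyst pre-activated with n-PrNH2, THF, rt; stopped at full conversion of 20
Reagents that add atoms: none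
Why: Iridium-catalysed asymmetric allylic etherification as in step 8; the carbonate ionises much faster than the aryl ether already present, the aryloxide attacks the substituted allyl terminus, and the same ligand sets C2 as S independently of C2'', so an error at either centre ends in a diastereomer and not in the enantiomer.

Step 15
Reactants: 23 the (S,S)-bis(1-arylallyl 2-vinylaryl ether)
Product: 24 (2S)-2-(4-{[(2S)-2-(4-benzyloxyphenyl)-5,7-dimethoxy-2H-chromen-6-yl]oxy}phenyl)-5,7-dimethoxy-2H-chromene
Conditions: second-generation Grubbs catalyst RuCl2(=CHPh)(H2IMes)(PCy3) (2 × 5 mol%), 1,4-benzoquinone (20 mol%), degassed CH2Cl2 (0.005 M), 40 °C, dark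
Reagents that add atoms: none
Why: Twofold ring-closing olefin metathesis, the known route from allyl 2-vinylaryl ethers to 2H-chromenes. The ruthenium benzylidene exchanges onto an allyl ether terminus, the new alkylidene adds to the neighbouring vinyl group in a [2+2] step, and cycloreversion of the ruthenacyclobutane releases the ring and a ruthenium methylidene that carries the chain; ethylene leaves the solution and drives both closures. Each ring closes as a six-membered 2H-pyran fused to its arene, with the new cis double bond C3=C4 (C3''=C4'') inside the ring. No stereocentre is formed, and C2 and C2'' lie outside the metallacycle and keep the S configuration set in steps 8 and 14. The step needs ring closure to outrun crossed and intermolecular metathesis; the substrate secures this because each vinyl group sits on the same ring as its own allyl ether, whereas a crossed closure would have to span the diaryl ether as a large ring, and high dilution supports it. It also needs the allylic hydrogens at C2 and C2'' to stay in place, so 1,4-benzoquinone is added to intercept ruthenium hydrides that would move the terminal double bonds towards oxygen, and 40 °C is well below the temperature of aryl allyl ether rearrangement. Light is excluded because 2H-chromenes open photochemically to achiral quinone methides.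

Step 16
Reactants: 24 the (2S,2''S)-bis(2H-chromene)
Product: 26 (2S,2''S)-bis(flavan-4-ol), 4'''-O-benzyl and 5,7,5'',7''-tetra-O-methyl, mixture of epimers at C4 and C4'', via bis-hydroperoxide 25 (not isolated)
Conditions: Co(acac)2 (20 mol%), PhSiH3, O2 (1 atm), THF, rt, dark; then PPh3
Reagents that add atoms: dioxygen, O=O
Why: Mukaiyama hydration; a trivalent cobalt hydride formed from divalent cobalt, silane and dioxygen transfers a hydrogen atom to C3 (C3''), the benzylic radical at C4 (C4''), stabilised by the oxygenated ring, is trapped by dioxygen, and the peroxide is reduced to the alcohol. The configuration at C4 is of no consequence because step 17 removes it.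

Step 17
Reactants: 26 the (2S,2''S)-bis(flavan-4-ol)
Product: 27 (2S,2''S)-4'''-O-benzyl-5,7,5'',7''-tetra-O-methyltetrahydrohinokiflavone
Conditions: Dess–Martin periodinane, NaHCO3, CH2Cl2, 0 °C to rt
Reagents that add atoms: none
Why: Periodinane oxidation of secondary benzylic alcohols; all C4 epimers converge on the diketone, and the buffered, near-neutral medium neither ionises the electron-rich benzylic alcohol nor opens the flavanone at C2.

Step 18
Reactants: 27 (2S,2''S)-4'''-O-benzyl-5,7,5'',7''-tetra-O-methyltetrahydrohinokiflavone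
Product: 28 7,7''-di-O-methyltetrahydrohinokiflavone
Conditions: BCl3, C6HMe5, CH2Cl2, −78 to −20 °C; then MeOH, aq. NaHCO3
Reagents that add atoms: none
Why: Chelation-controlled Lewis-acid dealkylation; BCl3 bound between each C4 carbonyl and its peri methoxy group cleaves only the 5- and 5''-methyl ethers, the aryl benzyl ether is cleaved at the same temperature with pentamethylbenzene trapping the benzyl cation, and the unchelated 7- and 7''-methyl ethers stay. The low temperature keeps the pyranone rings closed, so C2 and C2'' remain S.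

## Compound list

1 | 4-(benzyloxy)benzaldehyde | O=Cc1ccc(OCc2ccccc2)cc1 | starting material
2 | ethyl (E)-3-[4-(benzyloxy)phenyl]prop-2-enoate | CCOC(=O)/C=C/c1ccc(OCc2ccccc2)cc1 | intermediate
3 | (E)-3-[4-(benzyloxy)phenyl]prop-2-enal | O=C/C=C/c1ccc(OCc2ccccc2)cc1 | intermediate (not isolated)
4 | (E)-3-[4-(benzyloxy)phenyl]prop-2-en-1-ol | OC/C=C/c1ccc(OCc2ccccc2)cc1 | intermediate
5 | (E)-3-[4-(benzyloxy)phenyl]prop-2-en-1-yl methyl carbonate | COC(=O)OC/C=C/c1ccc(OCc2ccccc2)cc1 | intermediate
6 | syringaldehyde | COc1cc(C=O)cc(OC)c1O | starting material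
7 | 4-fluorobenzonitrile | N#Cc1ccc(F)cc1 | starting material
8 | 4-(4-formyl-2,6-dimethoxyphenoxy)benzonitrile | COc1cc(C=O)cc(OC)c1Oc1ccc(C#N)cc1 | intermediate
9 | 4-(4-cyanophenoxy)-3,5-dimethoxyphenyl formate | COc1cc(OC=O)cc(OC)c1Oc1ccc(C#N)cc1 | intermediate (not isolated)
10 | 4-(4-hydroxy-2,6-dimethoxyphenoxy)benzonitrile | COc1cc(O)cc(OC)c1Oc1ccc(C#N)cc1 | intermediate
11 | 4-[4-hydroxy-3-(hydroxymethyl)-2,6-dimethoxyphenoxy]benzonitrile | COc1cc(O)c(CO)c(OC)c1Oc1ccc(C#N)cc1 | intermediate (not isolated)
12 | 4-(3-formyl-4-hydroxy-2,6-dimethoxyphenoxy)benzonitrile | COc1cc(O)c(C=O)c(OC)c1Oc1ccc(C#N)cc1 | intermediate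
13 | 4-(3-ethenyl-4-hydroxy-2,6-dimethoxyphenoxy)benzonitrile | COc1cc(O)c(C=C)c(OC)c1Oc1ccc(C#N)cc1 | intermediate
14 | 4-{4-[(1S)-1-(4-benzyloxyphenyl)prop-2-enoxy]-3-ethenyl-2,6-dimethoxyphenoxy}benzonitrile | N#Cc1ccc(Oc2c(OC)cc(O[C@@H](C=C)c3ccc(OCc4ccccc4)cc3)c(C=C)c2OC)cc1 | intermediate
15 | (4-{4-[(1S)-1-(4-benzyloxyphenyl)prop-2-enoxy]-3-ethenyl-2,6-dimethoxyphenoxy}phenyl)methanimine | N=Cc1ccc(Oc2c(OC)cc(O[C@@H](C=C)c3ccc(OCc4ccccc4)cc3)c(C=C)c2OC)cc1 | intermediate (not isolated)
16 | 4-{4-[(1S)-1-(4-benzyloxyphenyl)prop-2-enoxy]-3-ethenyl-2,6-dimethoxyphenoxy}benzaldehyde | O=Cc1ccc(Oc2c(OC)cc(O[C@@H](C=C)c3ccc(OCc4ccccc4)cc3)c(C=C)c2OC)cc1 | intermediate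
17 | ethyl (E)-3-(4-{4-[(1S)-1-(4-benzyloxyphenyl)prop-2-enoxy]-3-ethenyl-2,6-dimethoxyphenoxy}phenyl)prop-2-enoate | CCOC(=O)/C=C/c1ccc(Oc2c(OC)cc(O[C@@H](C=C)c3ccc(OCc4ccccc4)cc3)c(C=C)c2OC)cc1 | intermediate
18 | (E)-3-(4-{4-[(1S)-1-(4-benzyloxyphenyl)prop-2-enoxy]-3-ethenyl-2,6-dimethoxyphenoxy}phenyl)prop-2-enal | O=C/C=C/c1ccc(Oc2c(OC)cc(O[C@@H](C=C)c3ccc(OCc4ccccc4)cc3)c(C=C)c2OC)cc1 | intermediate (not isolated)
19 | (E)-3-(4-{4-[(1S)-1-(4-benzyloxyphenyl)prop-2-enoxy]-3-ethenyl-2,6-dimethoxyphenoxy}phenyl)prop-2-en-1-ol | OC/C=C/c1ccc(Oc2c(OC)cc(O[C@@H](C=C)c3ccc(OCc4ccccc4)cc3)c(C=C)c2OC)cc1 | intermediate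
20 | (E)-3-(4-{4-[(1S)-1-(4-benzyloxyphenyl)prop-2-enoxy]-3-ethenyl-2,6-dimethoxyphenoxy}phenyl)prop-2-en-1-yl methyl carbonate | COC(=O)OC/C=C/c1ccc(Oc2c(OC)cc(O[C@@H](C=C)c3ccc(OCc4ccccc4)cc3)c(C=C)c2OC)cc1 | intermediate
21 | 2-hydroxy-4,6-dimethoxybenzaldehyde | COc1cc(O)c(C=O)c(OC)c1 | starting material
22 | 2-ethenyl-3,5-dimethoxyphenol | COc1cc(O)c(C=C)c(OC)c1 | intermediate
23 | (S,S)-bis(1-arylallyl 2-vinylaryl ether): 1-{[(1S)-1-(4-{4-[(1S)-1-(4-benzyloxyphenyl)prop-2-enoxy]-3-ethenyl-2,6-dimethoxyphenoxy}phenyl)prop-2-en-1-yl]oxy}-2-ethenyl-3,5-dimethoxybenzene | COc1cc(OC)c(C=C)c(c1)O[C@@H](C=C)c1ccc(Oc2c(OC)cc(O[C@@H](C=C)c3ccc(OCc4ccccc4)cc3)c(C=C)c2OC)cc1 | intermediate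
24 | (2S)-2-(4-{[(2S)-2-(4-benzyloxyphenyl)-5,7-dimethoxy-2H-chromen-6-yl]oxy}phenyl)-5,7-dimethoxy-2H-chromene | COc1cc(OC)c2c(c1)O[C@H](c1ccc(Oc3c(OC)cc4c(c3OC)C=C[C@@H](c3ccc(OCc5ccccc5)cc3)O4)cc1)C=C2 | intermediate
25 | (2S,2''S)-4,4''-bis(hydroperoxy)flavan dimer, 4'''-O-benzyl, 5,7,5'',7''-tetra-O-methyl, C4 and C4'' undefined | COc1cc(OC)c2c(c1)O[C@H](c1ccc(Oc3c(OC)cc4c(c3OC)C(OO)C[C@@H](c3ccc(OCc5ccccc5)cc3)O4)cc1)CC2OO | intermediate (not isolated)
26 | (2S,2''S)-bis(flavan-4-ol), 4'''-O-benzyl, 5,7,5'',7''-tetra-O-methyl, C4 and C4'' undefined | COc1cc(OC)c2c(c1)O[C@H](c1ccc(Oc3c(OC)cc4c(c3OC)C(O)C[C@@H](c3ccc(OCc5ccccc5)cc3)O4)cc1)CC2O | intermediate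
27 | (2S,2''S)-4'''-O-benzyl-5,7,5'',7''-tetra-O-methyltetrahydrohinokiflavone | COc1cc(OC)c2c(c1)O[C@H](c1ccc(Oc3c(OC)cc4c(c3OC)C(=O)C[C@@H](c3ccc(OCc5ccccc5)cc3)O4)cc1)CC2=O | intermediate
28 | 7,7''-di-O-methyltetrahydrohinokiflavone | COc1cc(O)c2c(c1)O[C@H](c1ccc(Oc3c(OC)cc4c(c3O)C(=O)C[C@@H](c3ccc(O)cc3)O4)cc1)CC2=O | target

## Step count and least certain steps

Total: 18 steps. Longest linear sequence: 14 steps, from 6 through steps 4 to 12 and 14 to 18.

**Step 15 (key step).**
- What may go wrong: intermolecular or crossed metathesis among the four alkenes; ruthenium hydride-induced migration of the allyl double bonds, which would erase C2 and C2''; slow turnover, because both vinyl groups sit between two ortho oxygen substituents.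
- Fallback: it sets out from 14 and returns at 24, closing the rings one at a time on dienes that each hold only two reacting alkenes.
  - Compound 14 is cyclised with the same catalyst to the chromene nitrile F1.
  - F1 is taken through the chemistry of steps 9 to 12: i-Bu2AlH to the chromene aldehyde F2, Horner–Wadsworth–Emmons olefination to the chromene cinnamate F3, i-Bu2AlH to the chromene allylic alcohol F4, and methyl chloroformate to the chromene carbonate F5.
  - F5 is etherified with 22 as in step 14 to the mono-chromene diene F6, and a second single ring closure of F6 gives 24.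

**Step 8 (the same concern applies more weakly to step 14).**
- What may go wrong: erosion of enantiomeric purity and of the branched-to-linear preference. The 4-benzyloxyphenyl group makes the product ether easy to re-ionise at iridium, and the ortho-substituted aryloxide is a hindered nucleophile.
- Fallback: it sets out from 4 and 13 and returns at 14, fixing the stereocentre by an epoxide opening instead of an allyl-metal substitution.
  - Sharpless asymmetric epoxidation of 4 (Ti(OiPr)4, L-(+)-diethyl tartrate, t-BuOOH, 4 Å sieves, CH2Cl2, −20 °C) gives the (2S,3S)-epoxy alcohol F7.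
  - The sodium phenoxide of 13 (NaOH, water/1,4-dioxane, 60 °C) opens F7 at the benzylic carbon with inversion to the (1R,2S)-diol F8.
  - F8 is converted with thiocarbonyldiimidazole into the cyclic thionocarbonate F9.
  - Corey–Winter fragmentation of F9 with 1,3-dimethyl-2-phenyl-1,3,2-diazaphospholidine at 40 °C gives the terminal alkene 14.

**Step 16.**
- What may go wrong: hydrogen abstraction by peroxyl radicals at the doubly activated C2–H and C2''–H, fragmentation of the benzylic hydroperoxides, or simple reduction of the double bonds in place of oxygenation.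
- Fallback: it sets out from 24 and returns at 26, using a polar instead of a radical Markovnikov functionalisation.
  - Copper hydride-catalysed hydroboration (CuCl, NaOtBu, 1,2-bis(diphenylphosphino)benzene, pinacolborane, THF, rt) places boron at the benzylic carbons and gives the bis(benzylic boronate) F10.
  - Oxidation of F10 with NaBO3 in aqueous THF gives 26.

**Step 18.**
- What may go wrong: Lewis-acid-promoted opening of a pyranone ring to the chalcone and reclosure, with loss of configuration at C2 or C2''; additional loss of the 7''-methyl group, which neighbours the diaryl ether oxygen; C-benzylation of ring A if the cation is not trapped.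
- Fallback: it sets out from 27 and returns at 28, separating the two deprotections.
  - Hydrogenolysis (H2, Pd/C, EtOAc, rt) removes the benzyl group under neutral conditions and gives the tetra-O-methyl phenol F11.
  - MgI2·OEt2 in THF at 50 °C then cleaves only the methyl ethers chelated to the C4 and C4'' carbonyl groups and gives 28.

**Step 13.**
- What may go wrong: incomplete methylenation of the phenoxide-deactivated aldehyde, and acid-triggered oligomerisation of the very electron-rich vinylphenol during isolation.
- Fallback: it sets out from 21 and 20 and returns at 23, reversing the order of the two operations.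
  - The sodium phenoxide of 21 is etherified with 20 under the conditions of step 14 to the aryl ether aldehyde F12.
  - Wittig methylenation of F12 (Ph3PCH3Br, KOtBu, THF) gives 23 without a free vinylphenol ever being handled.

## Further compounds

F1 | step 15 | 4-{[(2S)-2-(4-benzyloxyphenyl)-5,7-dimethoxy-2H-chromen-6-yl]oxy}benzonitrile | N#Cc1ccc(Oc2c(OC)cc3c(c2OC)C=C[C@@H](c2ccc(OCc4ccccc4)cc2)O3)cc1
F2 | step 15 | 4-{[(2S)-2-(4-benzyloxyphenyl)-5,7-dimethoxy-2H-chromen-6-yl]oxy}benzaldehyde | O=Cc1ccc(Oc2c(OC)cc3c(c2OC)C=C[C@@H](c2ccc(OCc4ccccc4)cc2)O3)cc1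
F3 | step 15 | ethyl (E)-3-(4-{[(2S)-2-(4-benzyloxyphenyl)-5,7-dimethoxy-2H-chromen-6-yl]oxy}phenyl)prop-2-enoate | CCOC(=O)/C=C/c1ccc(Oc2c(OC)cc3c(c2OC)C=C[C@@H](c2ccc(OCc4ccccc4)cc2)O3)cc1
F4 | step 15 | (E)-3-(4-{[(2S)-2-(4-benzyloxyphenyl)-5,7-dimethoxy-2H-chromen-6-yl]oxy}phenyl)prop-2-en-1-ol | OC/C=C/c1ccc(Oc2c(OC)cc3c(c2OC)C=C[C@@H](c2ccc(OCc4ccccc4)cc2)O3)cc1
F5 | step 15 | (E)-3-(4-{[(2S)-2-(4-benzyloxyphenyl)-5,7-dimethoxy-2H-chromen-6-yl]oxy}phenyl)prop-2-en-1-yl methyl carbonate | COC(=O)OC/C=C/c1ccc(Oc2c(OC)cc3c(c2OC)C=C[C@@H](c2ccc(OCc4ccccc4)cc2)O3)cc1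
F6 | step 15 | (2S)-2-(4-benzyloxyphenyl)-6-(4-{(1S)-1-[(2-ethenyl-3,5-dimethoxyphenyl)oxy]prop-2-en-1-yl}phenoxy)-5,7-dimethoxy-2H-chromene | COc1cc(OC)c(C=C)c(c1)O[C@@H](C=C)c1ccc(Oc2c(OC)cc3c(c2OC)C=C[C@@H](c2ccc(OCc4ccccc4)cc2)O3)cc1
F7 | step 8 | [(2S,3S)-3-(4-benzyloxyphenyl)oxiran-2-yl]methanol | OC[C@@H]1O[C@H]1c1ccc(OCc2ccccc2)cc1
F8 | step 8 | 4-{4-[(1R,2S)-1-(4-benzyloxyphenyl)-2,3-dihydroxypropoxy]-3-ethenyl-2,6-dimethoxyphenoxy}benzonitrile | N#Cc1ccc(Oc2c(OC)cc(O[C@@H]([C@@H](O)CO)c3ccc(OCc4ccccc4)cc3)c(C=C)c2OC)cc1
F9 | step 8 | 4-{4-[(R)-(4-benzyloxyphenyl)[(4S)-2-sulfanylidene-1,3-dioxolan-4-yl]methoxy]-3-ethenyl-2,6-dimethoxyphenoxy}benzonitrile | N#Cc1ccc(Oc2c(OC)cc(O[C@@H]([C@@H]3COC(=S)O3)c3ccc(OCc4ccccc4)cc3)c(C=C)c2OC)cc1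
F10 | step 16 | (2S,2''S)-bis(flavan) with pinacolboronate groups at C4 and C4'', 4'''-O-benzyl, 5,7,5'',7''-tetra-O-methyl | COc1cc(OC)c2c(c1)O[C@H](c1ccc(Oc3c(OC)cc4c(c3OC)C(B5OC(C)(C)C(C)(C)O5)C[C@@H](c3ccc(OCc6ccccc6)cc3)O4)cc1)CC2B1OC(C)(C)C(C)(C)O1
F11 | step 18 | (2S,2''S)-5,7,5'',7''-tetra-O-methyltetrahydrohinokiflavone | COc1cc(OC)c2c(c1)O[C@H](c1ccc(Oc3c(OC)cc4c(c3OC)C(=O)C[C@@H](c3ccc(O)cc3)O4)cc1)CC2=O
F12 | step 13 | 2-{[(1S)-1-(4-{4-[(1S)-1-(4-benzyloxyphenyl)prop-2-enoxy]-3-ethenyl-2,6-dimethoxyphenoxy}phenyl)prop-2-en-1-yl]oxy}-4,6-dimethoxybenzaldehyde | COc1cc(OC)c(C=O)c(c1)O[C@@H](C=C)c1ccc(Oc2c(OC)cc(O[C@@H](C=C)c3ccc(OCc4ccccc4)cc3)c(C=C)c2OC)cc1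
A1 | alternative 1 | 5,7,5'',7''-tetra-O-methyl-4'''-O-isopropylhinokiflavone | COc1cc(OC)c2c(c1)oc(-c1ccc(Oc3c(OC)cc4oc(-c5ccc(OC(C)C)cc5)cc(=O)c4c3OC)cc1)cc2=O
A2 | alternative 1 | 2-iodo-3,5-dimethoxyphenol | COc1cc(O)c(I)c(OC)c1
A3 | alternative 1 | 6-(4-ethynylphenoxy)-5,7-dimethoxy-2-(4-isopropoxyphenyl)-4H-chromen-4-one | C#Cc1ccc(Oc2c(OC)cc3oc(-c4ccc(OC(C)C)cc4)cc(=O)c3c2OC)cc1
A4 | alternative 2 | bis(2-hydroxyaryl 1,3-diketone) | COc1cc(OC)c(C(=O)CC(=O)c2ccc(Oc3c(OC)cc(O)c(C(=O)CC(=O)c4ccc(OC(C)C)cc4)c3OC)cc2)c(O)c1
A5 | alternative 2 | bis(O-aroyl 2-hydroxyacetophenone): 2-acetyl-3,5-dimethoxyphenyl 4-{3-acetyl-2,6-dimethoxy-4-[(4-isopropoxybenzoyl)oxy]phenoxy}benzoate | COc1cc(OC)c(C(C)=O)c(OC(=O)c2ccc(Oc3c(OC)cc(OC(=O)c4ccc(OC(C)C)cc4)c(C(C)=O)c3OC)cc2)c1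
A6 | alternative 3 | (2S,2''S)-bis-flavanone with free 5-hydroxyl, 5''-O-methyl and 4'''-O-benzyl protected | COc1cc(O)c2c(c1)O[C@H](c1ccc(Oc3c(OC)cc4c(c3OC)C(=O)C[C@@H](c3ccc(OCc5ccccc5)cc3)O4)cc1)CC2=O
A7 | alternative 3 | 1,3-dimethoxy-1-(trimethylsilyloxy)buta-1,3-diene | COC(=C)C=C(OC)O[Si](C)(C)C
A8 | alternative 3 | (2S)-2-(4-{[(2S)-2-(4-benzyloxyphenyl)-5,7-dimethoxy-4-oxochroman-6-yl]oxy}phenyl)-5-(phenylsulfinyl)-2,3-dihydro-4H-pyran-4-one | O=C1C[C@@H](c2ccc(Oc3c(OC)cc4c(c3OC)C(=O)C[C@@H](c3ccc(OCc5ccccc5)cc3)O4)cc2)OC=C1S(=O)c1ccccc1
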